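## Retrosynthetic overview
1. Lychnophorolide B comes from a C15-OTBDPS macrolactone by silyl removal. That macrolactone forms in one step, by intramolecular Cr(II) allylation of the C6 enal with a C7–C11–C13 allylic bromide. This closes the 10-membered ring and the α-methylene-γ-lactone together (C6–C7 bond, then lactonisation).
2. The allylic bromide comes from a Morita–Baylis–Hillman (MBH) adduct of the C7 aldehyde (SN2′ bromination). That aldehyde comes from ozonolysis of a prenyl-type alkene.
3. The 3(2H)-furanone forms by 5-endo-dig oxa-Michael cyclisation of an α-hydroxy-ynone. The ynone comes from a lithium acetylide of a (E)-enyne acetal adding to a Weinreb amide.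
4. C10 comes from (R)-citramalic acid. C8 is set by a C10-OH-directed syn reduction (Narasaka–Prasad). The (E)-enyne comes from 2-butyne-1,4-diol by Red-Al/I2 and Sonogashira coupling.

Assumptions:
- (R)-Citramalic acid is commercially available.
- The ester in the target is tiglate (E), as the SMILES shows.
- The C7 epimers in the MBH adduct are carried as a mixture and converge at step 18.
- Red-Al hydroalumination is directed by the free OH, putting iodine at C4 cis to CH2OH.

## Route

**Step 1**
Reactants: 1 (R)-citramalic acid
Product: 2 (R)-bis-Weinreb amide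
Conditions: MeNH(OMe)·HCl, EDC·HCl, HOBt, iPr2NEt, CH2Cl2/DMF, 0 °C → rt
Reagents that add atoms: N,O-dimethylhydroxylamine, CNOC
Why: Amide coupling converts both acids to Weinreb amides, so later organometallic additions stop at the ketone; C10 is untouched.

**Step 2**
Reactants: 2
Product: 3 hydroxy-enone Weinreb amide
Conditions: 2-methylprop-1-enylMgBr (2.5 equiv), THF, −20 → 0 °C
Reagents that add atoms: 2-methylprop-1-enylmagnesium bromide, CC(C)=C[Mg]Br
Why: The unhindered C8 amide reacts by Weinreb ketone synthesis. The C1 amide next to the tertiary Mg alkoxide is chelated and hindered, so it survives; no over-addition occurs.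

**Step 3**
Reactants: 3
Product: 4 syn-1,3-diol
Conditions: Et2BOMe, NaBH4, THF/MeOH 4:1, −78 °C
Reagents that add atoms: none
Why: Narasaka–Prasad reduction. A boron chelate of the C10-OH and the C8 ketone receives axial hydride, giving the syn-1,3-diol. This sets C8 as S relative to the C10 centre, which is R.

**Step 4**
Reactants: 4
Product: 5 C8-tiglate
Conditions: tigloyl chloride, pyridine, DMAP (cat.), CH2Cl2, 0 °C
Reagents that add atoms: tigloyl chloride, ClC(=O)/C(C)=C/C
Why: Acylation occurs only at the secondary C8-OH; the tertiary C10-OH is too hindered. The E-tiglate geometry is retained.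

**Step 5**
Reactants: 5
Product: 6 C10-OTMS ether
Conditions: 1-(trimethylsilyl)imidazole, CH2Cl2, rt
Reagents that add atoms: 1-(trimethylsilyl)imidazole, C[Si](C)(C)n1ccnc1
Why: Silylation masks the tertiary OH so the aldehyde formed in step 6 cannot close to a γ-lactol.

**Step 6**
Reactants: 6
Product: 7 α-tigloyloxy aldehyde
Conditions: O3, CH2Cl2, −78 °C; then Me2S
Reagents that add atoms: ozone, [O-][O+]=O
Why: Ozonolysis cleaves the electron-rich trisubstituted alkene faster than the conjugated tiglate C=C. This gives the C7 aldehyde and acetone; C8 is untouched.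

**Step 7**
Reactants: 7
Product: 8 MBH adduct (C7 epimeric mixture)
Conditions: ethyl acrylate (5 equiv), DABCO (0.3 equiv), neat, rt
Reagents that add atoms: ethyl acrylate, C=CC(=O)OCC
Why: Morita–Baylis–Hillman reaction installs the C11=C13/C12 ester unit. The new C7 carbinol is formed as a mixture, which is erased in step 18.

**Step 8**
Reactants: 8
Product: 9 C7-OTES ether
Conditions: TESCl, imidazole, DMF, 0 °C
Reagents that add atoms: chlorotriethylsilane, CC[Si](Cl)(CC)CC
Why: Capping C7-OH prevents acyl migration from C8 and alkoxide chemistry in step 15.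

**Step 9**
Reactants: 10 (2-butyne-1,4-diol)
Product: 11 mono-TBDPS ether
Conditions: NaH (1 equiv), TBDPSCl (1 equiv), THF, 0 °C
Reagents that add atoms: tert-butylchlorodiphenylsilane, CC(C)(C)[Si](Cl)(c1ccccc1)c1ccccc1
Why: Mono-silylation of the symmetric diol protects C15 with a robust group and leaves C6-OH free for directed hydroalumination.

**Step 10**
Reactants: 11
Product: 12 (Z)-iodoallylic alcohol
Conditions: Red-Al, THF, 0 °C; then I2, −78 °C
Reagents that add atoms: iodine, II
Why: OH-directed trans-hydroalumination followed by iodinolysis gives the vinyl iodide with I cis to CH2OH. This fixes the C4=C5 geometry required for the 10-ring (C6 cis to C3).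

**Step 11**
Reactants: 12
Product: 13 (Z)-iodoenal
Conditions: MnO2, CH2Cl2, rt
Reagents that add atoms: none
Why: MnO2 selectively oxidises the allylic alcohol with retention of alkene geometry.

**Step 12**
Reactants: 13
Product: 14 dimethyl acetal
Conditions: HC(OMe)3, PPTS, MeOH, rt
Reagents that add atoms: trimethyl orthoformate, COC(OC)OC
Why: Acetalisation masks the aldehyde so it survives the acetylide chemistry and stops C6 from attacking the ynone.

**Step 13**
Reactants: 14
Product: 15 TMS-enyne acetal
Conditions: TMS-acetylene, Pd(PPh3)2Cl2, CuI, Et3N, THF, rt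
Reagents that add atoms: trimethylsilylacetylene, C#C[Si](C)(C)C
Why: Sonogashira coupling on the vinyl iodide proceeds with retention of the alkene geometry.

**Step 14**
Reactants: 15
Product: 16 terminal enyne acetal
Conditions: K2CO3, MeOH, rt
Reagents that add atoms: none
Why: Base-mediated protodesilylation of the alkynyl C–Si bond; the acetal and TBDPS group are stable.

**Step 15**
Reactants: 9 and 16
Product: 17 ynone
Conditions: 16 + n-BuLi (2 equiv), THF, −78 °C; add 9, −78 → −40 °C
Reagents that add atoms: none
Why: Weinreb ketone synthesis. The lithium acetylide adds once to the C1 amide through a stable chelated intermediate. No stereocentre is created, and C10 is quaternary so it cannot epimerise.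

**Step 16**
Reactants: 17
Product: 18 furanone acetal
Conditions: K2CO3, EtOH, 0 °C
Reagents that add atoms: none
Why: Base removes the tertiary TMS ether. The C10 alkoxide then cyclises onto the ynone β-carbon by 5-endo-dig oxa-Michael addition, forming the 3(2H)-furanone with C10 retained. EtOH avoids ester exchange.

**Step 17**
Reactants: 18
Product: 19 enal with free C7-OH
Conditions: 1 M HCl, THF, rt
Reagents that add atoms: water, O
Why: Acid hydrolysis unmasks the aldehyde from the acetal and removes the TES group in one operation. TBDPS, tiglate and the furanone survive.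

**Step 18**
Reactants: 19
Product: 20 (Z)-allylic bromide
Conditions: MsCl, Et3N, CH2Cl2, 0 °C; then LiBr, THF, rt
Reagents that add atoms: lithium bromide, [Li+].[Br-]
Why: Mesylation followed by SN2′ displacement by bromide gives the trisubstituted 2-(bromomethyl)alkenoate. C7 becomes sp2, so the epimer mixture converges to one compound.

**Step 19**
Reactants: 20
Product: 21 TBDPS-protected macrolactone
Conditions: CrCl2 (8 equiv), DMF, 0.003 M, rt; then cat. p-TsOH if lactonisation is incomplete
Reagents that add atoms: none
Why: Intramolecular Nozaki–Hiyama–Kishi-type allylation. The allylchromium reacts at the γ-carbon (C7) with the Z-locked enal (C6), closing the 10-membered ring. Chair-like addition favours the trans relationship, which should give 6R,7R under C8 control. The C6 alkoxide then lactonises onto the ethyl ester to form the α-methylene-γ-lactone.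

**Step 20**
Reactants: 21
Product: 22 lychnophorolide B
Conditions: HF·pyridine, pyridine/THF, 0 °C → rt
Reagents that add atoms: none
Why: Fluoride-mediated cleavage of the primary TBDPS ether frees C15-OH. The tiglate, furanone and exo-methylene lactone tolerate buffered HF.

## Compound list
1 | (R)-citramalic acid | C[C@@](O)(CC(=O)O)C(=O)O | starting material
2 | bis-Weinreb amide of 1 | C[C@@](O)(CC(=O)N(C)OC)C(=O)N(C)OC | intermediate
3 | hydroxy-enone Weinreb amide | C[C@@](O)(CC(=O)C=C(C)C)C(=O)N(C)OC | intermediate
4 | syn-1,3-diol | C[C@@](O)(C[C@H](O)C=C(C)C)C(=O)N(C)OC | intermediate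
5 | C8 tiglate | C[C@@](O)(C[C@H](OC(=O)/C(C)=C/C)C=C(C)C)C(=O)N(C)OC | intermediate
6 | C10-OTMS ether | C[C@@](O[Si](C)(C)C)(C[C@H](OC(=O)/C(C)=C/C)C=C(C)C)C(=O)N(C)OC | intermediate
7 | α-tigloyloxy aldehyde | C[C@@](O[Si](C)(C)C)(C[C@H](OC(=O)/C(C)=C/C)C=O)C(=O)N(C)OC | intermediate
8 | MBH adduct (C7 epimers) | C[C@@](O[Si](C)(C)C)(C[C@H](OC(=O)/C(C)=C/C)C(O)C(=C)C(=O)OCC)C(=O)N(C)OC | intermediate
9 | C7-OTES ether | C[C@@](O[Si](C)(C)C)(C[C@H](OC(=O)/C(C)=C/C)C(O[Si](CC)(CC)CC)C(=C)C(=O)OCC)C(=O)N(C)OC | intermediate
10 | 2-butyne-1,4-diol | OCC#CCO | starting material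
11 | 4-(TBDPSO)but-2-yn-1-ol | OCC#CCO[Si](c1ccccc1)(c1ccccc1)C(C)(C)C | intermediate
12 | (Z)-3-iodo-4-(TBDPSO)but-2-en-1-ol | OC/C=C(\I)CO[Si](c1ccccc1)(c1ccccc1)C(C)(C)C | intermediate
13 | (Z)-3-iodo-4-(TBDPSO)but-2-enal | O=C/C=C(\I)CO[Si](c1ccccc1)(c1ccccc1)C(C)(C)C | intermediate
14 | dimethyl acetal of 13 | COC(OC)/C=C(\I)CO[Si](c1ccccc1)(c1ccccc1)C(C)(C)C | intermediate
15 | TMS-enyne acetal | COC(OC)/C=C(\C#C[Si](C)(C)C)CO[Si](c1ccccc1)(c1ccccc1)C(C)(C)C | intermediate
16 | terminal enyne acetal | COC(OC)/C=C(\C#C)CO[Si](c1ccccc1)(c1ccccc1)C(C)(C)C | intermediate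
17 | α-silyloxy ynone | COC(OC)/C=C(\C#CC(=O)[C@](C)(O[Si](C)(C)C)C[C@H](OC(=O)/C(C)=C/C)C(O[Si](CC)(CC)CC)C(=C)C(=O)OCC)CO[Si](c1ccccc1)(c1ccccc1)C(C)(C)C | intermediate
18 | furanone acetal | COC(OC)/C=C(\C1=CC(=O)[C@@](C)(C[C@H](OC(=O)/C(C)=C/C)C(O[Si](CC)(CC)CC)C(=C)C(=O)OCC)O1)CO[Si](c1ccccc1)(c1ccccc1)C(C)(C)C | intermediate
19 | furanone enal, free C7-OH | O=C/C=C(\C1=CC(=O)[C@@](C)(C[C@H](OC(=O)/C(C)=C/C)C(O)C(=C)C(=O)OCC)O1)CO[Si](c1ccccc1)(c1ccccc1)C(C)(C)C | intermediate
20 | (Z)-allylic bromide | O=C/C=C(\C1=CC(=O)[C@@](C)(C[C@H](OC(=O)/C(C)=C/C)/C=C(\CBr)C(=O)OCC)O1)CO[Si](c1ccccc1)(c1ccccc1)C(C)(C)C | intermediate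
21 | TBDPS-protected macrolactone | C=C1C(=O)O[C@@H]2/C=C(/CO[Si](c4ccccc4)(c4ccccc4)C(C)(C)C)C3=CC(=O)[C@@](C)(C[C@H](OC(=O)/C(C)=C/C)[C@@H]12)O3 | intermediate
22 | lychnophorolide B | C=C1C(=O)O[C@@H]2/C=C(/CO)C3=CC(=O)[C@@](C)(C[C@H](OC(=O)/C(C)=C/C)[C@@H]12)O3 | target

## Totals
Total steps: 20. Longest linear sequence: 14 steps (1→9, then 15→20).

Three steps most likely to fail:
1. **Step 19 (macrocyclic Cr allylation).** Yield, the C6/C7 diastereoselectivity and Z→E enal isomerisation are all uncertain. Fallback: build the trans α-methylene-γ-lactone first by allylboration of an enal with a γ-substituted 2-(alkoxycarbonyl)allylboronate, then close the ring by intramolecular Stille coupling between a 3-stannyl-furanone and a C4 vinyl iodide.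
2. **Step 3 (syn reduction next to a tertiary carbinol).** The dr depends on the Me versus amide preference in the boron chelate. Fallback: take the anti-diol from Evans–Saksena reduction and invert C8 by Mitsunobu with tiglic acid (PPh3, DIAD), which installs the tiglate at the same time.
3. **Step 7 (MBH on the α-acyloxy aldehyde).** The aldehyde may epimerise at C8, and the tiglate may migrate to the new C7-OH. Fallback: mask C8-O as a TBS ether in step 4 instead of tiglate, run the sequence unchanged, then remove TBS (HF·py) and install tiglate (Yamaguchi esterification) just before the final TBDPS removal.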